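Amounts first: north-east holds 10 mM of D and 2.00 equiv of Q, and its X is asked at 8.0 d. In the earlier runs X stays small beside D, for instance 2.2 % against 18.8 % at 4.00 d in eta. So X can be reckoned as a correction to D.

| flask | D | Q | remark | time |
|---|---|---|---|---|
| eta | 10 mM | 1.8 equiv | run made earlier |  |
| zeta | 10 mM | 3.8 equiv | run made earlier |  |
| north-east | 10 mM | 2.00 equiv |  | 8.0 d |
| north-west | 10 mM | 1.50 equiv |  | 8.0 d |
| south | 10 mM | 3.00 equiv |  | 8.0 d |

| run | time / d | X / % | D / % |
|---|---|---|---|
| eta | 0.333 | 8.2 | 59.7 |
| eta | 1.04 | 7.7 | 40.7 |
| eta | 1.67 | 5.4 | 31.3 |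
| eta | 3.00 | 4.6 | 23.2 |
| eta | 4.00 | 2.2 | 18.8 |
| zeta | 0.333 | 6.4 | 32.8 |
| zeta | 0.625 | 4.3 | 19.7 |
| zeta | 1.04 | 0.9 | 10.6 |
| zeta | 2.00 | 0.6 | 2.0 |
| zeta | 4.00 | 0 | 1.8 |

(standard deviation of a reading: 1 percentage point)

- the analysis behind the earlier runs scatters by 1 percentage point, standard deviation

- which of these holds the largest part of the D at the end of north-east (D / Z / X)
- which of these holds the largest part of the D at the end of north-west (D / Z / X)
- which of these holds the largest part of the D at the end of south (D / Z / X)
- X at the end of north-east, in percent of the D charged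

If D gives X and X goes on to Z, each step taking one Q, then Q multiplies both rates, and X over D need not depend on Q. Column against column, eta gives 0.137, 0.189, 0.173, 0.198 and 0.117. Zeta, with more Q, begins at 0.195 and 0.218. Its third row gives 0.0849, but X there is 0.9 % against a scatter of 1 percentage point.

Pooling eta with the zeta rows down to 1.04 d gives 0.168. This reading is the tracking ratio r, the steady-state value of X over D, and it carries the scatter of the readings.

D remains to be found. If Q falls in step with D, the loss of D goes as its square, and the reciprocal of D, taken as a fraction of the charge, should climb linearly. In eta it climbs from 2.46 at 1.04 d to 5.32 at 4.00 d, a slope of 0.967 /d. Continued to 8.0 d, that line gives D of 10.9 %, and r then gives X of 1.82 %. North-east has more Q than eta, so both figures should come out lower. The readings give X and D but not Z, so r says nothing about Z.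

The forecast names Z, Z and Z for north-east, north-west and south, and puts X at 1.2 % (0.5 % to 2.5 %), holding that “X never accumulates”.

North-east ends with D 7.22 %, X 1.28 % and Z 14.7 %, so Z leads of the three. Of the same three, north-west has D 24.1 % and Z 11.5 %, so D leads. Of the same three, south gives Z, at 16.0 %.

    D + Q → X (k = 6.10 /M/h)
    Q + X → G (k = 34.0 /M/h)
    Q ⇌ L (K = 0.910, k = 0.0890 /h)
    Q + X → Z (k = 6.50 /M/h)

In north-east X over D ends at 0.177, beside r of 0.168, while the reckoned D stood above the flask's 7.22 %. In north-east at 0.390 d, X is used by the turning of Q + X into G at 5.2 times the rate of the turning of Q + X into Z, and at 8.00 d G stands at 76.8 % against Z at 14.7 %. At 8.00 d, each step taken net, X is made at 0.849 of the rate at which it is used.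

The neighbour of north-east charged with 1.20 equiv of Q ends with D at 37.1 %, so r gives X of 6.23 %. The computed X is 6.55 %.

The numbers in the tables are simulated for substances that don't exist, noise included.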